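The vessel is a closed, stirred flask at constant temperature and volume, where a racemic substrate meets a single-handed partner. A short meeting was called to say how much left-handed product each of the flasks below holds at the asked time.

common to all: left-handed substrate 0.10 M; right-handed substrate 0.10 M
- violet: partner 1.1 equiv; run made earlier
- red: partner 14 equiv; run made earlier
- north-west: partner 1.20 equiv; time 25 h
- south: partner 3.80 equiv; time 25 h
- west: partner 0.830 equiv; time 25 h
- north-east: partner 1.70 equiv; time 25 h
- south-east: partner 10.0 equiv; time 25 h
- east: partner 2.50 equiv; time 25 h

- violet (time / h: left-handed product / %, left-handed substrate / %): 1.33: 1.6, 46.9; 3.00: 3.8, 45.1; 6.00: 5.4, 43.0; 10.0: 6.9, 41.2; 12.0: 7.3, 41.0; 20.0: 8.2, 39.9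
- red (time / h: left-handed product / %, left-handed substrate / %): 1.33: 18.1, 31.9; 2.50: 25.3, 25.9; 4.00: 28.7, 22.2; 6.00: 31.5, 20.6; 10.0: 34.6, 18.7; 20.0: 36.1, 17.9

(readings scatter by 0.3 percentage points)

1. ranking by amount of left-handed product, in percent of the left-handed substrate and right-handed substrate together charged, from high to low, at 25 h (north-west / south / west / north-east / south-east / east)
2. the amount of left-handed product, in percent of the left-handed substrate and right-handed substrate together charged of the flask you put first, at 25 h
3. the amount of left-handed product, in percent of the left-handed substrate and right-handed substrate together charged of the flask you put last, at 25 h

- partner is single-handed; left-handed substrate and right-handed substrate are mirror images of each other, charged as a racemate, each of them at the stated concentration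
- reactions considered so far: partner + left-handed substrate -> left-handed product; partner + right-handed substrate -> right-handed product; left-handed substrate <-> achiral form; right-handed substrate <-> achiral form; achiral form -> waste; 2 partner -> homo dimer; partner -> decomposed reagent
- the handed part of partner does not stay in what it makes, so the products of the two hands are mirror images too

The chair proposed asking first where the product stops, and only then how fast it gets there.

The first member reported that in the violet run left-handed product formed 6.26 times more slowly from 10.0 h to 20.0 h than from 1.33 h to 6.00 h. She noted that the left-handed substrate of violet fell by a factor of 1.18, which is less, so she put the fall of the rate down to the partner. The centres of those windows stand 11.3 h apart. From this she read the partner's working life, the time in which the rate of making product falls to 36.8% of its value, as 6.18 h.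

The second member objected that the red run, with 14 equiv of partner against violet's 1.1 equiv, might still be making product at 25 h. The first replied that, for a rate falling exponentially with that life, the product still to come is the rate at that moment times the working life. Red's late rate, carried forward to 25 h with violet's life, gives 0.18 percentage points, less than the scatter of a reading, 0.3 points.

The meeting therefore reckoned the asked values to be plateaus. Since the last reading of left-handed product rose from 8.2% at 1.1 equiv to 36.1% at 14 equiv, it expected the ranking to follow the partner charge, with the first flask under red's figure and the last under violet's.

The forecast reads south-east > south > east > north-east > north-west > west, with 33% and 6.7%, on the ground that “yield is set by the integrated exposure”.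

The flasks give south-east > south > east > north-east > north-west > west, with 32.6% first and 5.99% last.

    partner + left-handed substrate → left-handed product (k = 0.360 L mol⁻¹ h⁻¹)
    partner + right-handed substrate → right-handed product (k = 0.200 L mol⁻¹ h⁻¹)
    left-handed substrate ⇌ achiral form (K = 0.0340, k = 0.220 h⁻¹)
    right-handed substrate ⇌ achiral form (K = 0.0340, k = 0.220 h⁻¹)
    achiral form → waste (k = 0.250 h⁻¹)
    2 partner → homo dimer (k = 0.190 L mol⁻¹ h⁻¹)
    partner → decomposed reagent (k = 0.160 h⁻¹)

At 25 h west has stood through 4.05 of violet's working lives, and partner, the limiting reagent, is down to 0.478% of its charge. West's left-handed product reads 5.99% then and 6.01% at ten times the time. The substrate has not come to rest: at 60.0 h, 5.66 lives later, west's left-handed substrate has gone from 40.1% to 34.8% and its waste from 8.96% to 19.9%. North-west, after 40.5 lives at 250 h, reads left-handed product 8.30% against 8.26% at 25 h, while its left-handed substrate has fallen from 38.5% to 15.3% and its waste has risen from 8.67% to 55.9%.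

All runs were generated by integration with constants of no real substance; noise was put on by code.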